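In the summer run target fell from 46.8 % to 12.1 % between 0.667 min and 2.50 min, while the isomer of the product stayed at 23.9 % to 24.0 %.

| flask | substrate | partner | remark | time |
|---|---|---|---|---|
| summer | 1 mM | 1.5 mM | run made earlier |  |
| autumn | 1 mM | 0.75 mM | run made earlier |  |
| dusk | 1 mM | 3 mM | run made earlier |  |
| dawn | 1.5 mM | 1.5 mM | run made earlier |  |
| north-east | 1.0 mM (fed, over 2.0 min) | 1.50 mM | all else is in the flask from the start; the feed brings no volume worth counting | 2.5 min |
| north-west | 1.0 mM | 1.50 mM | everything together at the start | 2.5 min |
| east | 1.0 mM | 1.50 mM (in portions, 3, over 2.0 min) | first portion at the start, last at 2.0 min | 2.5 min |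
| south | 1.0 mM | 1.50 mM (fed, over 2.0 min) | all else is in the flask from the start; the feed brings no volume worth counting | 2.5 min |
| north | 1.0 mM (fed, over 12 s) | 1.50 mM | all else is in the flask from the start; the feed brings no volume worth counting | 2.5 min |

summer run (percent of the substrate charged)

| time / min | target / % | isomer of the product / % | substrate / % |
|---|---|---|---|
| 0.200 | 54.5 | 19.5 | 18.7 |
| 0.417 | 55.8 | 21.8 | 5.7 |
| 0.667 | 46.8 | 23.9 | 1.4 |
| 1.33 | 28.4 | 23.0 | 1.3 |
| 2.50 | 12.1 | 24.0 | 0 |

autumn run (percent of the substrate charged)

| time / s | target / % | isomer of the product / % | substrate / % |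
|---|---|---|---|
| 25.0 | 38.8 | 16.9 | 34.7 |
| 50.0 | 30.7 | 16.7 | 27.1 |
| 80.0 | 23.5 | 18.3 | 26.0 |
| 90.0 | 21.3 | 17.3 | 26.5 |
| 120 | 14.8 | 18.1 | 25.6 |

dusk run (percent of the substrate charged)

| time / s | target / % | isomer of the product / % | substrate / % |
|---|---|---|---|
| 10.0 | 64.3 | 23.2 | 3.0 |
| 30.0 | 54.8 | 23.4 | 0 |
| 60.0 | 35.7 | 23.0 | 0 |
| 80.0 | 26.7 | 22.4 | 0 |
| 120 | 17.2 | 23.0 | 0 |

dawn run (percent of the substrate charged)

| time / s | target / % | isomer of the product / % | substrate / % |
|---|---|---|---|
| 10.0 | 46.2 | 16.6 | 31.1 |
| 30.0 | 47.4 | 20.1 | 12.4 |
| 60.0 | 36.7 | 21.3 | 6.7 |
| 80.0 | 30.1 | 22.2 | 4.4 |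
| 120 | 17.2 | 22.0 | 2.1 |

(readings scatter by 1 percentage point)

- the flask with the highest share of target in target plus isomer of the product ("all alike" if they lie within 1.5 percentage points) (north-east / north-west / east / south / north / all alike)
- share of target in target plus isomer of the product at the end, north-east
- share of target in target plus isomer of the product at the end, north-west
- share of target in target plus isomer of the product at the end, east
- share of target in target plus isomer of the product at the end, south
- share of target in target plus isomer of the product at the end, north

1. I read target's decay constant from those two summer readings: 0.738 min⁻¹. In the dusk run I undid that decay on the first reading. This gave a target-to-isomer ratio at birth (selectivity factor) of 3.13.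

2. I called the delay factor the number by which spreading formation evenly over a window multiplies the end ratio of target to isomer, compared with formation at the start. It is (exp(x) − 1)/x, with x the decay constant times the window.

3. I turned the question round. With everything formed at the start, the end ratio is 0.495, a share of 33.1 %. For "all alike", a delay factor would have to stay below 1.07.

4. In the summer run substrate's lifetime read 0.119 min, far shorter than the 2.0 min feed. So I let north-east form target at the pace of its feed. Its delay factor is 2.29, well above that line, and its share is 53.1 %. North's 12 s feed gives 1.08, a share of 34.8 %. I did not reckon south or east. My pick was north-east.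

5. The forecast also chose north-east, with 56 % for north-east, 35 % for north-west, 50 % for east, 53 % for south and 37 % for north. Its grounds: “Feeding therefore cannot change the selectivity. It only delays target formation”.

6. The flasks gave 54.4 % for north-east, 33.2 % for north-west, 48.9 % for east, 49.8 % for south and 35.0 % for north, so north-east led.

    substrate + partner → target (k = 110 M⁻¹ s⁻¹)
    substrate + partner → isomer of the product (k = 35.0 M⁻¹ s⁻¹)
    substrate + partner → second isomer (k = 1.10 M⁻¹ s⁻¹)
    target → over-reaction product (k = 0.0130 s⁻¹)

The north-east ratio over the north-west ratio was 2.40, against my delay factor of 2.29. In north-east at 1.10 min, substrate's half-life through the target step was 0.10 min, far shorter than the feed. Target's lifetime, 1.28 min, was shorter than the feed too.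

7. The neighbour flask is north-east read at 6.0 min. The delay factor stays and the decay runs on, so the ratio becomes 0.0856, a share of 7.88 %. The computed share was 7.35 %.

All runs come from a simulation for substances that don't exist; the scatter is artificial.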